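The trimer is cut through ring A of the middle catechin unit. Its six carbons alternate between oxygen-bearing positions (C5, C7, C8a) and carbon- or hydrogen-bearing positions (C4a, C6, C8). This phloroglucinol pattern matches the polarity of a vinylketene joined to an ynol ether. Heating the epicatechin C4β siloxyalkyne 9 with cyclobutenone 40 forms C5–C6 and C7–C8 and re-forms C4a–C5. This builds the arene and the 4β→6 link in one neutral operation. Precursor 40 is a 3-alkoxycyclobutenone fused to the finished middle pyran ring (C2, C3, C4 set). It already bears the bottom catechin, through its C6, on C4.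

Key step: step 21

Remarks on the chemistry
- Stereochemical reading: the target is epicatechin-(4β→6)-catechin-(4α→6)-catechin, and the middle unit is 2,3-trans-3,4-trans.
- C4a of cyclobutenone 40 is a ninth, transient stereocentre. It is drawn as the (4aR) epimer expected from step 19, and it disappears on aromatisation.
- C4 of a cyclobutenone is not alkylated through its enolate, which would be a cyclobutadienolate. The C4–C4a bond therefore comes in with the ketene partner of a [2+2] cycloaddition, and the pyran ring is closed afterwards at O1–C8a.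
- Bottom C8 carries bromine as a spectator from step 6 to step 23. It blocks the more nucleophilic ring-A position so that carbon is attached at C6, and it leaves in the final hydrogenolysis.
- Locants C2, C3, C4, C4a, C5, C8 and C8a in open-chain compounds are those of the future middle unit.

Step 1
Reactants: 1 (−)-epicatechin
Product: 3 3,5,7,3′,4′-penta-O-benzylepicatechin, via tetra-O-benzylepicatechin 2 (not isolated)
Conditions: BnBr, K2CO3, DMF, 0 °C to rt; crude 2, then NaH, BnBr, Bu4NI (cat.), THF–DMF, 0 °C to rt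
Reagents that add atoms: benzyl bromide, BrCc1ccccc1
Why: Two-stage Williamson ether synthesis in which carbonate benzylates only the four phenols, mild enough to avoid C2 epimerisation, and hydride then serves the C3 alcohol, so no stereocentre is touched.

Step 2
Reactants: 3 3,5,7,3′,4′-penta-O-benzylepicatechin
Product: 4 4β-(2-ethoxyethoxy)penta-O-benzylepicatechin
Conditions: DDQ, 2-ethoxyethanol, CH2Cl2, rt
Reagents that add atoms: 2-ethoxyethanol, CCOCCO
Why: Oxidative benzylic C–H etherification in which DDQ abstracts hydride from C4 and the ring-A-stabilised cation is captured by the alcohol on the β face, opposite the 2-aryl and 3-benzyloxy groups; this centre is ionised again in step 3.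

Step 3
Reactants: 4 4β-(2-ethoxyethoxy)penta-O-benzylepicatechin; 5 potassium ethynyltrifluoroborate
Product: 6 4β-ethynylpenta-O-benzylepicatechin
Conditions: BF3·OEt2, 5 in excess, CH2Cl2, −78 to −30 °C
Reagents that add atoms: none
Why: Lewis-acid SN1 alkynylation of an activated benzylic ether by the alkynyldifluoroborane released from the trifluoroborate, in which attack on the half-chair C4 cation anti to the α-oriented 3-benzyloxy and 2-aryl groups sets 4β (3,4-trans), while excess nucleophile and low temperature hold back attack by ring A of a second molecule.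

Step 4
Reactants: 6 4β-ethynylpenta-O-benzylepicatechin
Product: 9 4β-[(triisopropylsiloxy)ethynyl]penta-O-benzylepicatechin, via lithium acetylide 7 (not isolated), via lithium ynolate 8 (not isolated)
Conditions: n-BuLi, THF, −78 °C; LiOOt-Bu (from t-BuOOH, LiHMDS, THF, −78 °C), to 0 °C; TIPSOTf, −78 to 0 °C
Reagents that add atoms: tert-butyl hydroperoxide, CC(C)(C)OO; triisopropylsilyl triflate, CC(C)[Si](C(C)C)(C(C)C)OS(=O)(=O)C(F)(F)F
Why: Acetylide oxidation with lithium tert-butyl peroxide gives the ynolate, and the bulky silyl triflate traps it on oxygen (ynolate O-silylation) to a chromatographically stable siloxyalkyne without touching C4.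

Step 5
Reactants: 10 (+)-catechin
Product: 12 3,5,7,3′,4′-penta-O-benzylcatechin, via tetra-O-benzylcatechin 11 (not isolated)
Conditions: BnBr, K2CO3, DMF, 0 °C to rt; crude 11, then NaH, BnBr, Bu4NI (cat.), THF–DMF, 0 °C to rt
Reagents that add atoms: benzyl bromide, BrCc1ccccc1
Why: The same two-stage Williamson ether synthesis as in step 1, leaving C2 and C3 unchanged.

Step 6
Reactants: 12 3,5,7,3′,4′-penta-O-benzylcatechin
Product: 13 8-bromopenta-O-benzylcatechin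
Conditions: NBS, CH2Cl2, −78 °C to rt
Reagents that add atoms: N-bromosuccinimide, O=C1CCC(=O)N1Br
Why: Electrophilic aromatic bromination, in which C8 is the most nucleophilic ring-A position of benzylated flavan-3-ols, so one equivalent of reagent caps C8 and leaves C6 as the only open ring-A site.

Step 7
Reactants: 13 8-bromopenta-O-benzylcatechin
Product: 15 8-bromopenta-O-benzylcatechin-6-carbaldehyde, via aryl iminium chloride 14 (not isolated)
Conditions: POCl3, DMF, 0 to 60 °C; then aq. NaOAc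
Reagents that add atoms: N,N-dimethylformamide, CN(C)C=O; water, O
Why: Vilsmeier–Haack formylation, in which the chloroiminium ion can only enter at C6, still activated by the flanking 5- and 7-benzyloxy groups, while the catechol diether ring B is far less reactive.

Step 8
Reactants: 15 8-bromopenta-O-benzylcatechin-6-carbaldehyde; 16 dimethyl (2-oxopropyl)phosphonate
Product: 17 (E)-4-(8-bromopenta-O-benzylcatechin-6-yl)but-3-en-2-one
Conditions: LiCl, i-Pr2NEt, MeCN, rt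
Reagents that add atoms: none
Why: Horner–Wadsworth–Emmons olefination under Masamune–Roush conditions with a stabilised β-ketophosphonate gives the (E)-enone and tolerates the hindered aldehyde.

Step 9
Reactants: 17 (E)-4-(8-bromopenta-O-benzylcatechin-6-yl)but-3-en-2-one
Product: 18 (S,E)-4-(8-bromopenta-O-benzylcatechin-6-yl)but-3-en-2-ol
Conditions: (R)-2-methyl-CBS-oxazaborolidine (cat.), catecholborane, toluene, −78 °C
Reagents that add atoms: none
Why: Corey–Bakshi–Shibata reduction in which the arylvinyl arm acts as the large group, so the (R)-catalyst should deliver hydride to the face that gives the (S)-carbinol, and catecholborane at low temperature leaves the alkene alone.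

Step 10
Reactants: 18 (S,E)-4-(8-bromopenta-O-benzylcatechin-6-yl)but-3-en-2-ol; 19 benzyloxyacetyl chloride
Product: 20 (S,E)-4-(8-bromopenta-O-benzylcatechin-6-yl)but-3-en-2-yl benzyloxyacetate
Conditions: Et3N, DMAP (cat.), CH2Cl2, −20 to 0 °C; base-washed silica
Reagents that add atoms: none
Why: DMAP-catalysed O-acylation proceeds with retention at the carbinol carbon, and basic handling avoids ionisation of the electron-rich allylic ester.

Step 11
Reactants: 20 (S,E)-4-(8-bromopenta-O-benzylcatechin-6-yl)but-3-en-2-yl benzyloxyacetate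
Product: 23 (2S,3S,4E)-2-benzyloxy-3-(8-bromopenta-O-benzylcatechin-6-yl)hex-4-enoic acid, via silyl ketene acetal 21 (not isolated), via trimethylsilyl ester 22 (not isolated)
Conditions: LDA, TMSCl, Et3N, THF, −78 °C to rt; aqueous work-up
Reagents that add atoms: none
Why: Ireland–Claisen rearrangement in which lithium chelation by the benzyloxy oxygen gives the (Z)-silyl ketene acetal, and the chair transition state with methyl, aryl and benzyloxy groups equatorial transfers the (S)-carbinol configuration to C3 (S) and C4 (S), the syn pair that becomes 3,4-trans in the pyran ring, leaving an (E)-propenyl group.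

Step 12
Reactants: 23 (2S,3S,4E)-2-benzyloxy-3-(8-bromopenta-O-benzylcatechin-6-yl)hex-4-enoic acid
Product: 24 N-methoxy-N-methylamide of 23
Conditions: MeNH(OMe)·HCl, EDCI·HCl, HOBt (cat.), N-methylmorpholine, CH2Cl2, 0 °C to rt
Reagents that add atoms: N,O-dimethylhydroxylamine hydrochloride, CNOC.Cl
Why: Carbodiimide amide coupling to the Weinreb amide runs under weakly basic conditions that do not epimerise the α-alkoxy centre C3.

Step 13
Reactants: 24 N-methoxy-N-methylamide of 23; 25 4-bromo-1,2-bis(benzyloxy)benzene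
Product: 27 (2S,3S,4E)-2-benzyloxy-1-[3,4-bis(benzyloxy)phenyl]-3-(8-bromopenta-O-benzylcatechin-6-yl)hex-4-en-1-one, via arylmagnesium bromide 26 (not isolated)
Conditions: 25, Mg, THF, rt to 40 °C; then 24, THF, −20 to 0 °C; aq. NH4Cl
Reagents that add atoms: none
Why: Weinreb ketone synthesis in which the chelated tetrahedral adduct stops after one addition, and an aryl Grignard reagent does not exchange with the ring-A bromide.

Step 14
Reactants: 27 (2S,3S,4E)-2-benzyloxy-1-[3,4-bis(benzyloxy)phenyl]-3-(8-bromopenta-O-benzylcatechin-6-yl)hex-4-en-1-one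
Product: 28 (1R,2S,3S,4E)-2-benzyloxy-1-[3,4-bis(benzyloxy)phenyl]-3-(8-bromopenta-O-benzylcatechin-6-yl)hex-4-en-1-ol
Conditions: Zn(BH4)2, Et2O–CH2Cl2, −30 to 0 °C
Reagents that add atoms: none
Why: Chelation-controlled ketone reduction in which zinc ties the carbonyl oxygen to the 3-benzyloxy oxygen and hydride enters from the side of C3–H, away from the C4 branch, giving the 2,3-anti alcohol (C2 R) that corresponds to the 2,3-trans ring.

Step 15
Reactants: 28 (1R,2S,3S,4E)-2-benzyloxy-1-[3,4-bis(benzyloxy)phenyl]-3-(8-bromopenta-O-benzylcatechin-6-yl)hex-4-en-1-ol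
Product: 29 triethylsilyl ether of 28
Conditions: TESOTf, 2,6-lutidine, CH2Cl2, −78 to 0 °C
Reagents that add atoms: triethylsilyl triflate, CC[Si](CC)(CC)OS(=O)(=O)C(F)(F)F
Why: Silyl triflate O-silylation masks the hindered C2 alcohol, which would otherwise trap the ketene of step 19, and proceeds with retention.

Step 16
Reactants: 29 triethylsilyl ether of 28
Product: 30 terminal alkene (C4–CH=CH2)
Conditions: ethylene (1 atm), second-generation Hoveyda–Grubbs catalyst (cat.), toluene, 40 °C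
Reagents that add atoms: ethylene, C=C
Why: Ethenolysis (cross metathesis with ethylene) in which the ruthenium methylidene engages the methyl-bearing alkene carbon, so the crowded C4 side is not approached and propene escapes.

Step 17
Reactants: 30 terminal alkene (C4–CH=CH2)
Product: 32 primary alcohol (C4–CH2CH2OH), via B-alkyl-9-BBN 31 (not isolated)
Conditions: 9-BBN, THF, rt to 50 °C; then NaOH, H2O2, 0 °C
Reagents that add atoms: hydrogen peroxide, OO
Why: Anti-Markovnikov hydroboration–oxidation places boron on the terminal carbon (C5) for steric reasons and spares benzyl ethers, the silyl ether and the aryl bromide.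

Step 18
Reactants: 32 primary alcohol (C4–CH2CH2OH)
Product: 34 (3S,4S,5R)-4-benzyloxy-5-[3,4-bis(benzyloxy)phenyl]-3-(8-bromopenta-O-benzylcatechin-6-yl)-5-(triethylsilyloxy)pentanoic acid, via aldehyde 33 (not isolated)
Conditions: TEMPO (cat.), PhI(OAc)2, MeCN–pH 7 buffer, rt
Reagents that add atoms: water, O
Why: Oxoammonium (TEMPO) oxidation takes the primary alcohol through the aldehyde hydrate to the acid under near-neutral conditions, and C4 is β to the new carbonyl and cannot epimerise.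

Step 19
Reactants: 34 (3S,4S,5R)-4-benzyloxy-5-[3,4-bis(benzyloxy)phenyl]-3-(8-bromopenta-O-benzylcatechin-6-yl)-5-(triethylsilyloxy)pentanoic acid; 35 ethoxyacetylene
Product: 38 4-substituted 3-ethoxycyclobut-2-enone, via acid chloride 36 (not isolated), via alkylketene 37 (not isolated)
Conditions: 1-chloro-N,N,2-trimethylprop-1-en-1-amine, CH2Cl2, 0 °C; then slow addition to 35 (excess), Et3N, CH2Cl2, 0 to 40 °C
Reagents that add atoms: none
Why: Ketene–alkoxyalkyne [2+2] cycloaddition in which the nucleophilic terminal carbon of 35 bonds to the ketene carbonyl carbon (C5–C8) and C4a–C8a then closes, fixing the 3-ethoxy-4-alkyl pattern, while closure anti to the aryl group on C4 should favour (4aR), a centre that is erased in step 21.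

Step 20
Reactants: 38 4-substituted 3-ethoxycyclobut-2-enone
Product: 40 pyran-fused cyclobutenone (2-oxabicyclo[4.2.0]oct-1(8)-en-7-one), via ammonium alkoxide 39 (not isolated)
Conditions: TBAF (dried over 4 Å MS), THF, −20 to 0 °C
Reagents that add atoms: none
Why: Fluoride desilylation followed by intramolecular oxa-Michael addition–elimination (vinylogous transesterification, 6-exo-trig at C8a) closes the pyran with all three substituents equatorial and retention at C2, and the aprotic basic medium avoids the proton shuttling that could move the alkene to C4a=C8a.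

Step 21
Reactants: 40 pyran-fused cyclobutenone (2-oxabicyclo[4.2.0]oct-1(8)-en-7-one); 9 4β-[(triisopropylsiloxy)ethynyl]penta-O-benzylepicatechin
Product: 45 protected trimer (middle 5-OH, 7-OTIPS, bottom 8-Br), via vinylketene 41 (not isolated), via 4-vinylcyclobutenone 42 (not isolated), via dienylketene 43 (not isolated), via cyclohexadienone 44 (not isolated)
Conditions: 9 (slight excess), toluene (concentrated), sealed tube, 80 °C then 120 °C, argon
Reagents that add atoms: none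
Why: Four-electron electrocyclic opening of 40 breaks C4a–C5 and gives vinylketene 41, whose C4a=C8a alkene stays inside the dihydropyran with hydrogen on the inner position so that no 1,5-hydrogen shift competes, and the alkyne carbon of 9 that bears top C4 attacks the ketene carbonyl carbon C5 while C7–C8 closes to give 42. A second four-electron opening (C5–C8) leads to dienylketene 43, six-electron electrocyclisation re-forms C4a–C5 (44), and enolisation delivers the C5 phenol 45. The reaction type is the Danheiser benzannulation of a cyclobutenone with a triisopropylsiloxyalkyne; what has not been tried is the size of both partners and the ring fusion of the vinylogous-ester cyclobutenone. The single ring closed, middle ring A, is closed by disrotatory six-electron electrocyclisation of the dienylketene. No stereocentre is created, the transient centres C4a and C8 are erased, and the eight stereocentres of the two halves are not addressed by neutral aprotic heating. The step needs one orientation of alkyne addition, and this is secured by the polarisation of the O–C≡C unit against the electrophilic ketene carbon, which places top C4 on C6 between the C5 hydroxyl and the C7 silyl ether.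

Step 22
Reactants: 45 protected trimer (middle 5-OH, 7-OTIPS, bottom 8-Br)
Product: 46 trideca-O-benzyl trimer with free middle 5,7-diol (bottom 8-Br)
Conditions: TBAF, AcOH, THF, 0 °C
Reagents that add atoms: none
Why: Fluoride cleavage of an aryl silyl ether is fast, and acetic acid buffering keeps the resorcinol protonated and the interflavan bonds intact.

Step 23
Reactants: 46 trideca-O-benzyl trimer with free middle 5,7-diol (bottom 8-Br)
Product: 47 epicatechin-(4β→6)-catechin-(4α→6)-catechin (target)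
Conditions: H2 (1 atm), Pd(OH)2/C, Et3N, THF–MeOH–H2O, rt; filtration under argon, lyophilisation
Reagents that add atoms: none
Why: Catalytic hydrogenolysis removes the thirteen benzyl ethers and hydrodebrominates bottom C8 in one operation, and triethylamine takes up the hydrogen bromide so that the acid-labile C4–C6 bonds survive.

Compound list
1 | (−)-epicatechin (2R,3R) | O[C@@H]1Cc2c(O)cc(O)cc2O[C@@H]1c1ccc(O)c(O)c1 | starting material
2 | 5,7,3′,4′-tetra-O-benzylepicatechin | O(Cc9ccccc9)c1cc(OCc9ccccc9)c2c(c1)O[C@H](c5ccc(OCc9ccccc9)c(OCc9ccccc9)c5)[C@H](O)C2 | intermediate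
3 | 3,5,7,3′,4′-penta-O-benzylepicatechin | O(Cc9ccccc9)c1cc(OCc9ccccc9)c2c(c1)O[C@H](c5ccc(OCc9ccccc9)c(OCc9ccccc9)c5)[C@H](OCc9ccccc9)C2 | intermediate
4 | 4β-(2-ethoxyethoxy)penta-O-benzylepicatechin | O(Cc9ccccc9)c1cc(OCc9ccccc9)c2c(c1)O[C@H](c5ccc(OCc9ccccc9)c(OCc9ccccc9)c5)[C@H](OCc9ccccc9)[C@H]2OCCOCC | intermediate
5 | potassium ethynyltrifluoroborate | [K+].C#C[B-](F)(F)F | starting material
6 | 4β-ethynylpenta-O-benzylepicatechin (2,3-cis-3,4-trans) | O(Cc9ccccc9)c1cc(OCc9ccccc9)c2c(c1)O[C@H](c5ccc(OCc9ccccc9)c(OCc9ccccc9)c5)[C@H](OCc9ccccc9)[C@H]2C#C | intermediate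
7 | lithium acetylide of 6 | O(Cc9ccccc9)c1cc(OCc9ccccc9)c2c(c1)O[C@H](c5ccc(OCc9ccccc9)c(OCc9ccccc9)c5)[C@H](OCc9ccccc9)[C@H]2C#C[Li] | intermediate
8 | lithium ynolate (top C4–C≡C–OLi) | O(Cc9ccccc9)c1cc(OCc9ccccc9)c2c(c1)O[C@H](c5ccc(OCc9ccccc9)c(OCc9ccccc9)c5)[C@H](OCc9ccccc9)[C@H]2C#CO[Li] | intermediate
9 | 4β-[(triisopropylsiloxy)ethynyl]penta-O-benzylepicatechin | O(Cc9ccccc9)c1cc(OCc9ccccc9)c2c(c1)O[C@H](c5ccc(OCc9ccccc9)c(OCc9ccccc9)c5)[C@H](OCc9ccccc9)[C@H]2C#CO[Si](C(C)C)(C(C)C)C(C)C | intermediate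
10 | (+)-catechin (2R,3S) | O[C@H]1Cc2c(O)cc(O)cc2O[C@@H]1c1ccc(O)c(O)c1 | starting material
11 | 5,7,3′,4′-tetra-O-benzylcatechin | c4c(OCc9ccccc9)cc6c(c4OCc9ccccc9)C[C@H](O)[C@@H](c5ccc(OCc9ccccc9)c(OCc9ccccc9)c5)O6 | intermediate
12 | 3,5,7,3′,4′-penta-O-benzylcatechin | c4c(OCc9ccccc9)cc6c(c4OCc9ccccc9)C[C@H](OCc9ccccc9)[C@@H](c5ccc(OCc9ccccc9)c(OCc9ccccc9)c5)O6 | intermediate
13 | 8-bromopenta-O-benzylcatechin | c4c(OCc9ccccc9)c(Br)c6c(c4OCc9ccccc9)C[C@H](OCc9ccccc9)[C@@H](c5ccc(OCc9ccccc9)c(OCc9ccccc9)c5)O6 | intermediate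
14 | C6 (dimethyliminio)methyl chloride of 13 | C[N+](C)=Cc4c(OCc9ccccc9)c(Br)c6c(c4OCc9ccccc9)C[C@H](OCc9ccccc9)[C@@H](c5ccc(OCc9ccccc9)c(OCc9ccccc9)c5)O6.[Cl-] | intermediate
15 | 8-bromopenta-O-benzylcatechin-6-carbaldehyde | O=Cc4c(OCc9ccccc9)c(Br)c6c(c4OCc9ccccc9)C[C@H](OCc9ccccc9)[C@@H](c5ccc(OCc9ccccc9)c(OCc9ccccc9)c5)O6 | intermediate
16 | dimethyl (2-oxopropyl)phosphonate | COP(=O)(CC(C)=O)OC | starting material
17 | (E)-4-(8-bromopenta-O-benzylcatechin-6-yl)but-3-en-2-one | CC(=O)/C=C/c4c(OCc9ccccc9)c(Br)c6c(c4OCc9ccccc9)C[C@H](OCc9ccccc9)[C@@H](c5ccc(OCc9ccccc9)c(OCc9ccccc9)c5)O6 | intermediate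
18 | (S,E)-4-(8-bromopenta-O-benzylcatechin-6-yl)but-3-en-2-ol | C[C@H](O)/C=C/c4c(OCc9ccccc9)c(Br)c6c(c4OCc9ccccc9)C[C@H](OCc9ccccc9)[C@@H](c5ccc(OCc9ccccc9)c(OCc9ccccc9)c5)O6 | intermediate
19 | benzyloxyacetyl chloride | O=C(Cl)COCc1ccccc1 | starting material
20 | (S,E)-4-(8-bromopenta-O-benzylcatechin-6-yl)but-3-en-2-yl benzyloxyacetate | C[C@H](OC(=O)COCc9ccccc9)/C=C/c4c(OCc9ccccc9)c(Br)c6c(c4OCc9ccccc9)C[C@H](OCc9ccccc9)[C@@H](c5ccc(OCc9ccccc9)c(OCc9ccccc9)c5)O6 | intermediate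
21 | (Z)-trimethylsilyl ketene acetal of 20 (OSi cis to OBn) | C[C@H](O/C(O[Si](C)(C)C)=C/OCc9ccccc9)/C=C/c4c(OCc9ccccc9)c(Br)c6c(c4OCc9ccccc9)C[C@H](OCc9ccccc9)[C@@H](c5ccc(OCc9ccccc9)c(OCc9ccccc9)c5)O6 | intermediate
22 | trimethylsilyl ester of 23 | C[Si](C)(C)OC(=O)[C@@H](OCc9ccccc9)[C@H](c4c(OCc9ccccc9)c(Br)c6c(c4OCc9ccccc9)C[C@H](OCc9ccccc9)[C@@H](c5ccc(OCc9ccccc9)c(OCc9ccccc9)c5)O6)/C=C/C | intermediate
23 | (2S,3S,4E)-2-benzyloxy-3-(8-bromopenta-O-benzylcatechin-6-yl)hex-4-enoic acid (acid C1, C2, C3 = middle C2, C3, C4) | OC(=O)[C@@H](OCc9ccccc9)[C@H](c4c(OCc9ccccc9)c(Br)c6c(c4OCc9ccccc9)C[C@H](OCc9ccccc9)[C@@H](c5ccc(OCc9ccccc9)c(OCc9ccccc9)c5)O6)/C=C/C | intermediate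
24 | N-methoxy-N-methylamide of 23 | CON(C)C(=O)[C@@H](OCc9ccccc9)[C@H](c4c(OCc9ccccc9)c(Br)c6c(c4OCc9ccccc9)C[C@H](OCc9ccccc9)[C@@H](c5ccc(OCc9ccccc9)c(OCc9ccccc9)c5)O6)/C=C/C | intermediate
25 | 4-bromo-1,2-bis(benzyloxy)benzene | Brc1ccc(OCc2ccccc2)c(OCc2ccccc2)c1 | starting material
26 | 3,4-bis(benzyloxy)phenylmagnesium bromide | Br[Mg]c1ccc(OCc2ccccc2)c(OCc2ccccc2)c1 | intermediate
27 | aryl ketone (C2 carbonyl, C3 S, C4 S, E-propenyl) | O=C(c5ccc(OCc9ccccc9)c(OCc9ccccc9)c5)[C@@H](OCc9ccccc9)[C@H](c4c(OCc9ccccc9)c(Br)c6c(c4OCc9ccccc9)C[C@H](OCc9ccccc9)[C@@H](c5ccc(OCc9ccccc9)c(OCc9ccccc9)c5)O6)/C=C/C | intermediate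
28 | C2 alcohol (C2 R, C3 S, C4 S; 2,3-anti) | O[C@H](c5ccc(OCc9ccccc9)c(OCc9ccccc9)c5)[C@@H](OCc9ccccc9)[C@H](c4c(OCc9ccccc9)c(Br)c6c(c4OCc9ccccc9)C[C@H](OCc9ccccc9)[C@@H](c5ccc(OCc9ccccc9)c(OCc9ccccc9)c5)O6)/C=C/C | intermediate
29 | triethylsilyl ether of 28 | CC[Si](CC)(CC)O[C@H](c5ccc(OCc9ccccc9)c(OCc9ccccc9)c5)[C@@H](OCc9ccccc9)[C@H](c4c(OCc9ccccc9)c(Br)c6c(c4OCc9ccccc9)C[C@H](OCc9ccccc9)[C@@H](c5ccc(OCc9ccccc9)c(OCc9ccccc9)c5)O6)/C=C/C | intermediate
30 | terminal alkene (C4–CH=CH2) | CC[Si](CC)(CC)O[C@H](c5ccc(OCc9ccccc9)c(OCc9ccccc9)c5)[C@@H](OCc9ccccc9)[C@H](c4c(OCc9ccccc9)c(Br)c6c(c4OCc9ccccc9)C[C@H](OCc9ccccc9)[C@@H](c5ccc(OCc9ccccc9)c(OCc9ccccc9)c5)O6)C=C | intermediate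
31 | B-alkyl-9-borabicyclo[3.3.1]nonane from 30 | CC[Si](CC)(CC)O[C@H](c5ccc(OCc9ccccc9)c(OCc9ccccc9)c5)[C@@H](OCc9ccccc9)[C@H](c4c(OCc9ccccc9)c(Br)c6c(c4OCc9ccccc9)C[C@H](OCc9ccccc9)[C@@H](c5ccc(OCc9ccccc9)c(OCc9ccccc9)c5)O6)CCB1C2CCCC1CCC2 | intermediate
32 | primary alcohol (C4–CH2CH2OH) | CC[Si](CC)(CC)O[C@H](c5ccc(OCc9ccccc9)c(OCc9ccccc9)c5)[C@@H](OCc9ccccc9)[C@H](c4c(OCc9ccccc9)c(Br)c6c(c4OCc9ccccc9)C[C@H](OCc9ccccc9)[C@@H](c5ccc(OCc9ccccc9)c(OCc9ccccc9)c5)O6)CCO | intermediate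
33 | aldehyde (C4–CH2CHO) | CC[Si](CC)(CC)O[C@H](c5ccc(OCc9ccccc9)c(OCc9ccccc9)c5)[C@@H](OCc9ccccc9)[C@H](c4c(OCc9ccccc9)c(Br)c6c(c4OCc9ccccc9)C[C@H](OCc9ccccc9)[C@@H](c5ccc(OCc9ccccc9)c(OCc9ccccc9)c5)O6)CC=O | intermediate
34 | (3S,4S,5R)-pentanoic acid (C4–C4aH2–C5O2H, C2–OTES) | CC[Si](CC)(CC)O[C@H](c5ccc(OCc9ccccc9)c(OCc9ccccc9)c5)[C@@H](OCc9ccccc9)[C@H](c4c(OCc9ccccc9)c(Br)c6c(c4OCc9ccccc9)C[C@H](OCc9ccccc9)[C@@H](c5ccc(OCc9ccccc9)c(OCc9ccccc9)c5)O6)CC(=O)O | intermediate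
35 | ethoxyacetylene | C#COCC | starting material
36 | acid chloride of 34 | CC[Si](CC)(CC)O[C@H](c5ccc(OCc9ccccc9)c(OCc9ccccc9)c5)[C@@H](OCc9ccccc9)[C@H](c4c(OCc9ccccc9)c(Br)c6c(c4OCc9ccccc9)C[C@H](OCc9ccccc9)[C@@H](c5ccc(OCc9ccccc9)c(OCc9ccccc9)c5)O6)CC(=O)Cl | intermediate
37 | alkylketene (C4–C4aH=C5=O) | CC[Si](CC)(CC)O[C@H](c5ccc(OCc9ccccc9)c(OCc9ccccc9)c5)[C@@H](OCc9ccccc9)[C@H](c4c(OCc9ccccc9)c(Br)c6c(c4OCc9ccccc9)C[C@H](OCc9ccccc9)[C@@H](c5ccc(OCc9ccccc9)c(OCc9ccccc9)c5)O6)C=C=O | intermediate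
38 | 3-ethoxycyclobut-2-enone carrying the C4–C3–C2 chain on its C4 (= C4a, R) | CC[Si](CC)(CC)O[C@H](c5ccc(OCc9ccccc9)c(OCc9ccccc9)c5)[C@@H](OCc9ccccc9)[C@H](c4c(OCc9ccccc9)c(Br)c6c(c4OCc9ccccc9)C[C@H](OCc9ccccc9)[C@@H](c5ccc(OCc9ccccc9)c(OCc9ccccc9)c5)O6)[C@H]1C(=O)C=C1OCC | intermediate
39 | tetrabutylammonium C2-alkoxide of desilylated 38 | [O-][C@H](c5ccc(OCc9ccccc9)c(OCc9ccccc9)c5)[C@@H](OCc9ccccc9)[C@H](c4c(OCc9ccccc9)c(Br)c6c(c4OCc9ccccc9)C[C@H](OCc9ccccc9)[C@@H](c5ccc(OCc9ccccc9)c(OCc9ccccc9)c5)O6)[C@H]1C(=O)C=C1OCC.CCCC[N+](CCCC)(CCCC)CCCC | intermediate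
40 | pyran-fused cyclobutenone: 3-[3,4-bis(benzyloxy)phenyl]-4-benzyloxy-5-(8-bromopenta-O-benzylcatechin-6-yl)-2-oxabicyclo[4.2.0]oct-1(8)-en-7-one (all pyran substituents equatorial, C4a R) | O=C1C=C2O[C@H](c5ccc(OCc9ccccc9)c(OCc9ccccc9)c5)[C@@H](OCc9ccccc9)[C@H](c4c(OCc9ccccc9)c(Br)c6c(c4OCc9ccccc9)C[C@H](OCc9ccccc9)[C@@H](c5ccc(OCc9ccccc9)c(OCc9ccccc9)c5)O6)[C@@H]12 | intermediate
41 | vinylketene (O=C5=C8H on C8a of the 4H-dihydropyran, C4a=C8a) | O=C=CC1=C[C@@H](c4c(OCc9ccccc9)c(Br)c6c(c4OCc9ccccc9)C[C@H](OCc9ccccc9)[C@@H](c5ccc(OCc9ccccc9)c(OCc9ccccc9)c5)O6)[C@H](OCc9ccccc9)[C@@H](c5ccc(OCc9ccccc9)c(OCc9ccccc9)c5)O1 | intermediate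
42 | 4-(dihydropyranyl)cyclobutenone (C5, C6, C7, C8 ring; C8 epimers) | O(Cc9ccccc9)c1cc(OCc9ccccc9)c2c(c1)O[C@H](c5ccc(OCc9ccccc9)c(OCc9ccccc9)c5)[C@H](OCc9ccccc9)[C@H]2C3=C(O[Si](C(C)C)(C(C)C)C(C)C)C(C3=O)C7=C[C@@H](c4c(OCc9ccccc9)c(Br)c6c(c4OCc9ccccc9)C[C@H](OCc9ccccc9)[C@@H](c5ccc(OCc9ccccc9)c(OCc9ccccc9)c5)O6)[C@H](OCc9ccccc9)[C@@H](c5ccc(OCc9ccccc9)c(OCc9ccccc9)c5)O7 | intermediate
43 | dienylketene (C6 and C8a cis on C7=C8) | O(Cc9ccccc9)c1cc(OCc9ccccc9)c2c(c1)O[C@H](c5ccc(OCc9ccccc9)c(OCc9ccccc9)c5)[C@H](OCc9ccccc9)[C@H]2C(=C=O)/C(O[Si](C(C)C)(C(C)C)C(C)C)=C\C7=C[C@@H](c4c(OCc9ccccc9)c(Br)c6c(c4OCc9ccccc9)C[C@H](OCc9ccccc9)[C@@H](c5ccc(OCc9ccccc9)c(OCc9ccccc9)c5)O6)[C@H](OCc9ccccc9)[C@@H](c5ccc(OCc9ccccc9)c(OCc9ccccc9)c5)O7 | intermediate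
44 | cyclohexa-2,4-dienone (keto tautomer of 45, C4a–H) | O(Cc9ccccc9)c1cc(OCc9ccccc9)c2c(c1)O[C@H](c5ccc(OCc9ccccc9)c(OCc9ccccc9)c5)[C@H](OCc9ccccc9)[C@H]2C3=C(O[Si](C(C)C)(C(C)C)C(C)C)C=C7O[C@H](c5ccc(OCc9ccccc9)c(OCc9ccccc9)c5)[C@@H](OCc9ccccc9)[C@H](c4c(OCc9ccccc9)c(Br)c6c(c4OCc9ccccc9)C[C@H](OCc9ccccc9)[C@@H](c5ccc(OCc9ccccc9)c(OCc9ccccc9)c5)O6)C7C3=O | intermediate
45 | protected trimer: middle 5-OH, 7-OTIPS, bottom 8-Br, thirteen benzyl ethers | O(Cc9ccccc9)c1cc(OCc9ccccc9)c2c(c1)O[C@H](c5ccc(OCc9ccccc9)c(OCc9ccccc9)c5)[C@H](OCc9ccccc9)[C@H]2c3c(O[Si](C(C)C)(C(C)C)C(C)C)cc7c(c3O)[C@@H](c4c(OCc9ccccc9)c(Br)c6c(c4OCc9ccccc9)C[C@H](OCc9ccccc9)[C@@H](c5ccc(OCc9ccccc9)c(OCc9ccccc9)c5)O6)[C@H](OCc9ccccc9)[C@@H](c5ccc(OCc9ccccc9)c(OCc9ccccc9)c5)O7 | intermediate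
46 | trideca-O-benzyl trimer, middle 5,7-diol, bottom 8-Br | O(Cc9ccccc9)c1cc(OCc9ccccc9)c2c(c1)O[C@H](c5ccc(OCc9ccccc9)c(OCc9ccccc9)c5)[C@H](OCc9ccccc9)[C@H]2c3c(O)cc7c(c3O)[C@@H](c4c(OCc9ccccc9)c(Br)c6c(c4OCc9ccccc9)C[C@H](OCc9ccccc9)[C@@H](c5ccc(OCc9ccccc9)c(OCc9ccccc9)c5)O6)[C@H](OCc9ccccc9)[C@@H](c5ccc(OCc9ccccc9)c(OCc9ccccc9)c5)O7 | intermediate
47 | epicatechin-(4β→6)-catechin-(4α→6)-catechin | Oc1cc(O)c2c(c1)O[C@H](c1ccc(O)c(O)c1)[C@H](O)[C@H]2c1c(O)cc2c(c1O)[C@@H](c1c(O)cc3c(c1O)C[C@H](O)[C@@H](c1ccc(O)c(O)c1)O3)[C@H](O)[C@@H](c1ccc(O)c(O)c1)O2 | target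

Total step count: 23. Longest linear sequence: 19 steps (steps 5 to 23); the siloxyalkyne arm takes 4 steps.

Steps most likely to fail

Step 21. The vinylogous-ester cyclobutenone may open more slowly than the siloxyalkyne decays. The crowded vinylketene may dimerise or revert instead of accepting the bulky alkyne. The fallback sets out from 4 and 13 and comes back at 47. It replaces ring construction by halogen-capped Friedel–Crafts flavanol condensation.
- 13 is oxidised with DDQ and 2-ethoxyethanol to 8-bromo-4β-(2-ethoxyethoxy)penta-O-benzylcatechin F1.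
- TMSOTf-promoted condensation of F1 with excess 13 can only use C6 of 13. It proceeds trans to the 3-benzyloxy group and gives the 8,8-dibromo catechin-(4α→6)-catechin decabenzyl ether F2.
- 4 is capped with NBS to 8-bromo-4β-(2-ethoxyethoxy)penta-O-benzylepicatechin F3.
- F3 is condensed with F2 at the only free position of the middle ring A (C6) to give the tribromo pentadeca-O-benzyl trimer F4.
- Hydrogenolysis of F4 over Pd(OH)2/C with Et3N gives 47.

Step 19. Dimerisation of the aldoketene may outrun its cycloaddition with the moderately nucleophilic ynol ether, and facial selectivity at C4a may be poor. The fallback sets out from 34 and comes back at 40, so it also bypasses step 20.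
- Ketene 37, generated as before, is intercepted by 1,1-diethoxyethene, a much stronger ketenophile, to give the 2-substituted 3,3-diethoxycyclobutanone F5.
- HF·pyridine removes the silyl group, and the C2 hydroxyl exchanges with one ethoxy group to give the bicyclic mixed ketal F6.
- LiHMDS at −78 °C deprotonates the unhindered C8 methylene, and E1cB loss of ethoxide places the alkene at C8=C8a, giving 40.

Step 3. Self-condensation of the C4 cation with ring A of a second molecule may outrun alkynyl transfer from boron. The fallback sets out from 4 and comes back at 8, and so at 9 after the silylation of step 4.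
- 4 is ionised with catalytic TMSOTf in the presence of 1-(tert-butyldimethylsilyloxy)-1-methoxyethene. This Mukaiyama-type alkylation uses a far stronger π-nucleophile and attacks the same β face, giving methyl (penta-O-benzylepicatechin-4β-yl)acetate F7.
- Two rounds of enolate bromination (LiHMDS, BrCF2CF2Br) give the α,α-dibromo ester F8.
- t-BuLi at −78 to 0 °C effects double bromine–lithium exchange with loss of lithium methoxide and delivers ynolate 8.

Further compounds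
F1 | step 21 | 8-bromo-4β-(2-ethoxyethoxy)penta-O-benzylcatechin | c4c(OCc9ccccc9)c(Br)c6c(c4OCc9ccccc9)[C@H](OCCOCC)[C@H](OCc9ccccc9)[C@@H](c5ccc(OCc9ccccc9)c(OCc9ccccc9)c5)O6
F2 | step 21 | 8,8-dibromo catechin-(4α→6)-catechin decabenzyl ether | c3c(OCc9ccccc9)c(Br)c7c(c3OCc9ccccc9)[C@@H](c4c(OCc9ccccc9)c(Br)c6c(c4OCc9ccccc9)C[C@H](OCc9ccccc9)[C@@H](c5ccc(OCc9ccccc9)c(OCc9ccccc9)c5)O6)[C@H](OCc9ccccc9)[C@@H](c5ccc(OCc9ccccc9)c(OCc9ccccc9)c5)O7
F3 | step 21 | 8-bromo-4β-(2-ethoxyethoxy)penta-O-benzylepicatechin | O(Cc9ccccc9)c1cc(OCc9ccccc9)c2c(c1Br)O[C@H](c5ccc(OCc9ccccc9)c(OCc9ccccc9)c5)[C@H](OCc9ccccc9)[C@H]2OCCOCC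
F4 | step 21 | tribromo pentadeca-O-benzyl trimer | O(Cc9ccccc9)c1cc(OCc9ccccc9)c2c(c1Br)O[C@H](c5ccc(OCc9ccccc9)c(OCc9ccccc9)c5)[C@H](OCc9ccccc9)[C@H]2c3c(OCc9ccccc9)c(Br)c7c(c3OCc9ccccc9)[C@@H](c4c(OCc9ccccc9)c(Br)c6c(c4OCc9ccccc9)C[C@H](OCc9ccccc9)[C@@H](c5ccc(OCc9ccccc9)c(OCc9ccccc9)c5)O6)[C@H](OCc9ccccc9)[C@@H](c5ccc(OCc9ccccc9)c(OCc9ccccc9)c5)O7
F5 | step 19 | 2-substituted 3,3-diethoxycyclobutanone (C2–OTES) | CC[Si](CC)(CC)O[C@H](c5ccc(OCc9ccccc9)c(OCc9ccccc9)c5)[C@@H](OCc9ccccc9)[C@H](c4c(OCc9ccccc9)c(Br)c6c(c4OCc9ccccc9)C[C@H](OCc9ccccc9)[C@@H](c5ccc(OCc9ccccc9)c(OCc9ccccc9)c5)O6)[C@H]1C(=O)CC1(OCC)OCC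
F6 | step 19 | bicyclic mixed ketal (1-ethoxy-2-oxabicyclo[4.2.0]octan-7-one) | O=C1CC2(OCC)O[C@H](c5ccc(OCc9ccccc9)c(OCc9ccccc9)c5)[C@@H](OCc9ccccc9)[C@H](c4c(OCc9ccccc9)c(Br)c6c(c4OCc9ccccc9)C[C@H](OCc9ccccc9)[C@@H](c5ccc(OCc9ccccc9)c(OCc9ccccc9)c5)O6)[C@@H]12
F7 | step 3 | methyl (penta-O-benzylepicatechin-4β-yl)acetate | O(Cc9ccccc9)c1cc(OCc9ccccc9)c2c(c1)O[C@H](c5ccc(OCc9ccccc9)c(OCc9ccccc9)c5)[C@H](OCc9ccccc9)[C@H]2CC(=O)OC
F8 | step 3 | methyl 2,2-dibromo-2-(penta-O-benzylepicatechin-4β-yl)acetate | O(Cc9ccccc9)c1cc(OCc9ccccc9)c2c(c1)O[C@H](c5ccc(OCc9ccccc9)c(OCc9ccccc9)c5)[C@H](OCc9ccccc9)[C@H]2C(Br)(Br)C(=O)OC
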